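**Plan**
1. Reading of the target: in the cis-fused 3,7-dioxabicyclo[3.3.0]octane both aryl groups (at C2 and C6) are endo, so H–C2 and H–C6 are exo (all-S, "diaxial" furofuran). The dihydrobenzofuran is 2,3-cis (2S,3S).
2. Cuts: the bond from dihydrobenzofuran C5 to C2 of the bicycle, then the guaiacyl–C6 bond, each back to an aryllithium and a lactone carbonyl of the C2-symmetric bislactone 7. The C1–C5 bond of 7 goes back to two enolates of one acyl oxazolidinone. The dihydrobenzofuran C2–C3 bond goes back to an aryldiazoacetate and its O–CH2Ar bond.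
3. Forward: enolate homodimerisation and double lactonisation give bicycle 7. Aryllithium addition and silane reduction install the guaiacyl ring (lactone 12). Rh(II) C–H insertion closes the dihydrobenzofuran. The key step joins aryllithium 24 to C2 of 12 and re-forms the second tetrahydrofuran ring by reductive etherification. Desilylation finishes.
4. Stereochemistry: C1/C5 come from the (S)-oxazolidinone. C2 and C6 come from hydride delivery to the convex face of planar 2-aryl oxocarbenium ions (exo H, endo aryl), which makes the key step stereoconvergent. Dihydrobenzofuran C2/C3 (cis) come from the chiral dirhodium catalyst.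

Key step: step 15

Assumption: dirhodium tetrakis[N-phthaloyl-(R)-tert-leucinate], Rh2(R-PTTL)4, is taken to give the (2S,3R)-cis ester 21; if the sense of induction is the opposite, the (S)-catalyst is used.

**Route**

Step 1
Reactants: 1 3-(benzyloxy)propanoic acid; 2 (S)-4-benzyloxazolidin-2-one
Product: 3 (S)-4-benzyl-3-[3-(benzyloxy)propanoyl]oxazolidin-2-one
Conditions: PivCl, Et3N, THF, −20 °C; then 2, LiCl, rt
Reagents that add atoms: none
Why: Mixed-anhydride N-acylation of the oxazolidinone (Evans imide formation); no stereocentre is formed.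

Step 2
Reactants: 3 (S)-4-benzyl-3-[3-(benzyloxy)propanoyl]oxazolidin-2-one (2 equiv)
Product: 5 (2S,3S)-1,4-bis[(S)-4-benzyl-2-oxooxazolidin-3-yl]-2,3-bis[(benzyloxy)methyl]butane-1,4-dione, via lithium Z-enolate 4 (not isolated)
Conditions: LDA, THF, −78 °C; then CuCl2 (DMF solution), −78 → −40 °C
Reagents that add atoms: none
Why: Oxidative homocoupling of a chiral imide enolate (Cu(II)-mediated enolate dimerisation): one-electron oxidation of the chelated Z-enolate 4 and C–C coupling on the face anti to the auxiliary benzyl group at both termini should give the C2-symmetric (2S,3S) dimer.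

Step 3
Reactants: 5 (2S,3S)-bis(benzyloxymethyl) bis-imide
Product: 7 (1S,5S)-3,7-dioxabicyclo[3.3.0]octane-2,6-dione, via diol bis-imide 6 (not isolated)
Conditions: H2 (1 atm), 10% Pd/C, EtOAc; then TsOH·H2O (cat.), toluene, 60 °C
Reagents that add atoms: none
Why: Hydrogenolysis of both benzyl ethers followed by acid-catalysed double lactonisation (5-exo-trig acyl transfer of each γ-hydroxy imide, which releases the auxiliary); no stereocentre is touched and the (2S,3S) array can close only to the cis-fused bicycle.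

Step 4
Reactants: 8 4-bromo-2-methoxyphenol
Product: 9 (4-bromo-2-methoxyphenoxy)triisopropylsilane
Conditions: TIPSCl, imidazole, DMF, rt
Reagents that add atoms: triisopropylsilyl chloride, CC(C)[Si](Cl)(C(C)C)C(C)C
Why: Phenol silylation; the TIPS ether tolerates the organolithium, Lewis-acid and amidine-base steps that follow.

Step 5
Reactants: 9 (4-bromo-2-methoxyphenoxy)triisopropylsilane; 7 (1S,5S)-3,7-dioxabicyclo[3.3.0]octane-2,6-dione (1.5 equiv, excess recovered)
Product: 12 (1S,5S,6S)-6-[3-methoxy-4-(triisopropylsilyloxy)phenyl]-3,7-dioxabicyclo[3.3.0]octan-2-one (aryl endo), via aryllithium 10 (not isolated), via hemiketal 11 (not isolated)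
Conditions: n-BuLi, THF, −78 °C; cannulate into 7, THF, −78 °C; AcOH; then Et3SiH, BF3·OEt2 (promoter), CH2Cl2, −78 → −40 °C
Reagents that add atoms: none
Why: Br–Li exchange, 1,2-addition of the aryllithium to one of the two homotopic lactone carbonyls of 7 (only one mono-adduct is possible) and ionic hydrogenation of the hemiketal through the planar 6-aryl oxocarbenium ion, where hydride should enter on the convex face of the cis-fused bicycle and leave the aryl group endo (6S).

Step 6
Reactants: 13 2-(2-hydroxy-3-methoxyphenyl)acetic acid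
Product: 14 methyl 2-(2-hydroxy-3-methoxyphenyl)acetate
Conditions: MeOH, H2SO4 (cat.), reflux
Reagents that add atoms: methanol, CO
Why: Fischer esterification; in methanol any benzofuranone formed by lactonisation is opened to the methyl ester.

Step 7
Reactants: 14 methyl 2-(2-hydroxy-3-methoxyphenyl)acetate
Product: 15 methyl 2-(5-bromo-2-hydroxy-3-methoxyphenyl)acetate
Conditions: NBS, MeCN, 0 °C
Reagents that add atoms: N-bromosuccinimide, O=C1CCC(=O)N1Br
Why: Electrophilic aromatic bromination directed by the free phenol, whose two ortho positions are blocked, so bromine should enter para to OH (the future C5 of the dihydrobenzofuran).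

Step 8
Reactants: 16 vanillin
Product: 17 3-methoxy-4-(triisopropylsilyloxy)benzaldehyde
Conditions: TIPSCl, imidazole, DMF, rt
Reagents that add atoms: triisopropylsilyl chloride, CC(C)[Si](Cl)(C(C)C)C(C)C
Why: Phenol silylation.

Step 9
Reactants: 17 3-methoxy-4-(triisopropylsilyloxy)benzaldehyde
Product: 18 [3-methoxy-4-(triisopropylsilyloxy)phenyl]methanol
Conditions: NaBH4, MeOH, 0 °C
Reagents that add atoms: none
Why: Borohydride reduction of the aldehyde.

Step 10
Reactants: 15 methyl 2-(5-bromo-2-hydroxy-3-methoxyphenyl)acetate; 18 [3-methoxy-4-(triisopropylsilyloxy)phenyl]methanol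
Product: 19 methyl 2-(5-bromo-3-methoxy-2-{[3-methoxy-4-(triisopropylsilyloxy)benzyl]oxy}phenyl)acetate
Conditions: PPh3, DIAD, THF, 0 °C → rt
Reagents that add atoms: none
Why: Mitsunobu etherification of the acidic bromophenol with the primary benzylic alcohol.

Step 11
Reactants: 19 aryl benzyl ether ester
Product: 20 methyl 2-(5-bromo-3-methoxy-2-{[3-methoxy-4-(triisopropylsilyloxy)benzyl]oxy}phenyl)-2-diazoacetate
Conditions: p-ABSA, DBU, MeCN, 0 °C → rt
Reagents that add atoms: 4-acetamidobenzenesulfonyl azide, CC(=O)Nc1ccc(cc1)S(=O)(=O)N=[N+]=[N-]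
Why: Regitz diazo transfer to the arylacetate.

Step 12
Reactants: 20 aryldiazoacetate
Product: 21 methyl (2S,3R)-5-bromo-7-methoxy-2-[3-methoxy-4-(triisopropylsilyloxy)phenyl]-2,3-dihydro-1-benzofuran-3-carboxylate (2,3-cis)
Conditions: Rh2(R-PTTL)4 (1 mol %), toluene, −60 °C
Reagents that add atoms: none
Why: Rh(II)-carbenoid intramolecular 1,5 C–H insertion of the donor/acceptor carbenoid into the ArCH2–O bond, where the concerted insertion in the chiral carboxylate pocket should give the 2,3-cis ring and the catalyst enantiomer fixes the absolute configuration.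

Step 13
Reactants: 21 cis ester
Product: 22 [(2S,3S)-5-bromo-7-methoxy-2-[3-methoxy-4-(triisopropylsilyloxy)phenyl]-2,3-dihydro-1-benzofuran-3-yl]methanol (cis)
Conditions: DIBAL-H, CH2Cl2, −78 → −20 °C; Rochelle salt
Reagents that add atoms: none
Why: Hydride reduction of the ester under non-basic conditions, so the kinetic cis relationship at C2/C3 is kept and the aryl bromide survives.

Step 14
Reactants: 22 cis alcohol
Product: 23 {[(2S,3S)-5-bromo-7-methoxy-2-[3-methoxy-4-(triisopropylsilyloxy)phenyl]-2,3-dihydro-1-benzofuran-3-yl]methoxy}(tert-butyl)dimethylsilane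
Conditions: TBSCl, imidazole, DMF, rt
Reagents that add atoms: tert-butyldimethylsilyl chloride, CC(C)(C)[Si](C)(C)Cl
Why: Silylation of the primary alcohol before metalation.

Step 15
Reactants: 23 silylated 5-bromodihydrobenzofuran; 12 endo-aryl lactone
Product: 26 tris-silyl ether of the target, (1S,2S,5S,6S)-2-[dihydrobenzofuran-5-yl]-6-aryl-3,7-dioxabicyclo[3.3.0]octane, via aryllithium 24 (not isolated), via hemiketal 25 (not isolated)
Conditions: n-BuLi, THF, −78 °C; 12 (1.0 equiv), −78 °C; AcOH; then Et3SiH, BF3·OEt2 (promoter), CH2Cl2, −78 → −40 °C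
Reagents that add atoms: none
Why: Br–Li exchange gives aryllithium 24, which adds once to the lactone carbonyl C2 of 12; after protic quench the crude hemiketal 25 (both anomers and the ring-opened hydroxy ketone) is ionised by BF3·OEt2 to one planar 2-aryl oxocarbenium ion, which Et3SiH reduces. The closest known reaction type is the aryllithium-to-lactone addition followed by silane reduction used for C-aryl glycosides and 2-aryl tetrahydrofurans. The C2–O3 bond of the second tetrahydrofuran ring is re-closed by 5-exo-trig attack of the C4 hydroxyl on the aryl ketone (hemiketalisation) before loss of the hydroxyl, so the ring closure is a reductive etherification. The new stereocentre C2 is controlled by the cis-fused bicycle: hydride should enter on the convex (exo) face, anti to the other ring and its endo aryl group, which places the dihydrobenzofuranyl group endo (2S), and every isomer of 25 converges on this configuration. The step needs mono-addition, secured by the tetrahedral lithium alkoxide at −78 °C and 1:1 stoichiometry, and kinetic control in the reduction, secured by short contact at or below −40 °C so that the electron-rich benzylic ethers (C2, C6, dihydrobenzofuran C2) are not re-ionised.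

Step 16
Reactants: 26 tris-silyl ether
Product: 27 target, 4-[(2S,3S)-3-(hydroxymethyl)-5-[(1S,2S,5S,6S)-6-(4-hydroxy-3-methoxyphenyl)-3,7-dioxabicyclo[3.3.0]octan-2-yl]-7-methoxy-2,3-dihydro-1-benzofuran-2-yl]-2-methoxyphenol
Conditions: TBAF, AcOH, THF, 0 °C → rt
Reagents that add atoms: none
Why: Fluoride cleavage of the two aryl TIPS ethers and the primary TBS ether; the AcOH buffer keeps the freed phenols protonated so that the para-hydroxybenzylic ethers are not opened via quinone methides.

**Compound list**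
1 | 3-(benzyloxy)propanoic acid | OC(=O)CCOCc1ccccc1 | starting material
2 | (S)-4-benzyloxazolidin-2-one | O=C1N[C@@H](Cc2ccccc2)CO1 | starting material
3 | (S)-4-benzyl-3-[3-(benzyloxy)propanoyl]oxazolidin-2-one | O=C1OC[C@H](Cc2ccccc2)N1C(=O)CCOCc1ccccc1 | intermediate
4 | lithium Z-enolate of 3 | [Li+].[O-]/C(N1[C@@H](Cc2ccccc2)COC1=O)=C\COCc1ccccc1 | intermediate
5 | (2S,3S)-1,4-bis[(S)-4-benzyl-2-oxooxazolidin-3-yl]-2,3-bis[(benzyloxy)methyl]butane-1,4-dione | O=C1OC[C@H](Cc2ccccc2)N1C(=O)[C@H](COCc1ccccc1)[C@@H](COCc1ccccc1)C(=O)N1[C@@H](Cc2ccccc2)COC1=O | intermediate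
6 | (2S,3S)-1,4-bis[(S)-4-benzyl-2-oxooxazolidin-3-yl]-2,3-bis(hydroxymethyl)butane-1,4-dione | O=C1OC[C@H](Cc2ccccc2)N1C(=O)[C@H](CO)[C@@H](CO)C(=O)N1[C@@H](Cc2ccccc2)COC1=O | intermediate
7 | (1S,5S)-3,7-dioxabicyclo[3.3.0]octane-2,6-dione | O=C1OC[C@@H]2[C@H]1COC2=O | intermediate
8 | 4-bromo-2-methoxyphenol | COc1cc(Br)ccc1O | starting material
9 | (4-bromo-2-methoxyphenoxy)triisopropylsilane | COc1cc(Br)ccc1O[Si](C(C)C)(C(C)C)C(C)C | intermediate
10 | [3-methoxy-4-(triisopropylsilyloxy)phenyl]lithium | [Li]c1ccc(O[Si](C(C)C)(C(C)C)C(C)C)c(OC)c1 | intermediate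
11 | (1S,5S)-6-hydroxy-6-[3-methoxy-4-(triisopropylsilyloxy)phenyl]-3,7-dioxabicyclo[3.3.0]octan-2-one (anomer mixture) | COc1cc(C2(O)OC[C@@H]3[C@H]2COC3=O)ccc1O[Si](C(C)C)(C(C)C)C(C)C | intermediate
12 | (1S,5S,6S)-6-[3-methoxy-4-(triisopropylsilyloxy)phenyl]-3,7-dioxabicyclo[3.3.0]octan-2-one | COc1cc([C@H]2OC[C@@H]3[C@H]2COC3=O)ccc1O[Si](C(C)C)(C(C)C)C(C)C | intermediate
13 | 2-(2-hydroxy-3-methoxyphenyl)acetic acid | COc1cccc(CC(=O)O)c1O | starting material
14 | methyl 2-(2-hydroxy-3-methoxyphenyl)acetate | COC(=O)Cc1cccc(OC)c1O | intermediate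
15 | methyl 2-(5-bromo-2-hydroxy-3-methoxyphenyl)acetate | COC(=O)Cc1cc(Br)cc(OC)c1O | intermediate
16 | vanillin | COc1cc(C=O)ccc1O | starting material
17 | 3-methoxy-4-(triisopropylsilyloxy)benzaldehyde | COc1cc(C=O)ccc1O[Si](C(C)C)(C(C)C)C(C)C | intermediate
18 | [3-methoxy-4-(triisopropylsilyloxy)phenyl]methanol | COc1cc(CO)ccc1O[Si](C(C)C)(C(C)C)C(C)C | intermediate
19 | methyl 2-(5-bromo-3-methoxy-2-{[3-methoxy-4-(triisopropylsilyloxy)benzyl]oxy}phenyl)acetate | COC(=O)Cc1cc(Br)cc(OC)c1OCc1ccc(O[Si](C(C)C)(C(C)C)C(C)C)c(OC)c1 | intermediate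
20 | methyl 2-(5-bromo-3-methoxy-2-{[3-methoxy-4-(triisopropylsilyloxy)benzyl]oxy}phenyl)-2-diazoacetate | COC(=O)C(=[N+]=[N-])c1cc(Br)cc(OC)c1OCc1ccc(O[Si](C(C)C)(C(C)C)C(C)C)c(OC)c1 | intermediate
21 | methyl (2S,3R)-5-bromo-7-methoxy-2-[3-methoxy-4-(triisopropylsilyloxy)phenyl]-2,3-dihydro-1-benzofuran-3-carboxylate (cis) | Brc1cc(OC)c2c(c1)[C@@H](C(=O)OC)[C@@H](c1ccc(O[Si](C(C)C)(C(C)C)C(C)C)c(OC)c1)O2 | intermediate
22 | [(2S,3S)-5-bromo-7-methoxy-2-[3-methoxy-4-(triisopropylsilyloxy)phenyl]-2,3-dihydro-1-benzofuran-3-yl]methanol (cis) | Brc1cc(OC)c2c(c1)[C@@H](CO)[C@@H](c1ccc(O[Si](C(C)C)(C(C)C)C(C)C)c(OC)c1)O2 | intermediate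
23 | TBS ether of 22 | Brc1cc(OC)c2c(c1)[C@@H](CO[Si](C)(C)C(C)(C)C)[C@@H](c1ccc(O[Si](C(C)C)(C(C)C)C(C)C)c(OC)c1)O2 | intermediate
24 | 5-lithio derivative of 23 | [Li]c1cc(OC)c2c(c1)[C@@H](CO[Si](C)(C)C(C)(C)C)[C@@H](c1ccc(O[Si](C(C)C)(C(C)C)C(C)C)c(OC)c1)O2 | intermediate
25 | 2-hydroxy-2-aryl hemiketal from 24 and 12 (anomer mixture) | COc1cc([C@H]2OC[C@@H]3[C@H]2COC3(O)c2cc(OC)c3c(c2)[C@@H](CO[Si](C)(C)C(C)(C)C)[C@@H](c2ccc(O[Si](C(C)C)(C(C)C)C(C)C)c(OC)c2)O3)ccc1O[Si](C(C)C)(C(C)C)C(C)C | intermediate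
26 | tris-silyl ether of the target (two aryl OTIPS, one CH2OTBS) | COc1cc([C@H]2OC[C@@H]3[C@H]2CO[C@@H]3c2cc(OC)c3c(c2)[C@@H](CO[Si](C)(C)C(C)(C)C)[C@@H](c2ccc(O[Si](C(C)C)(C(C)C)C(C)C)c(OC)c2)O3)ccc1O[Si](C(C)C)(C(C)C)C(C)C | intermediate
27 | CNP0303197.1 | COc1cc([C@H]2OC[C@@H]3[C@H]2CO[C@@H]3c2cc(OC)c3c(c2)[C@@H](CO)[C@@H](c2ccc(O)c(OC)c2)O3)ccc1O | target

**Step count and risks**
Total steps: 16. Longest linear sequence: 9 steps (13 → 27; steps 6, 7, 10–16).

Steps most likely to fail:

1. Step 15. The Lewis acid may re-ionise the electron-rich benzylic C–O bonds (the new C2–O3 bond, C6–O7 and the cis-dihydrobenzofuran C2–O1 bond), which would epimerise them towards the exo/trans isomers or lead to silane over-reduction. A second aryllithium addition to the ring-opened ketone is also possible. Fallback: set out from hemiketal 25, isolated after the protic quench. Eliminating the C2 hydroxyl (MsCl, Et3N, DMAP, CH2Cl2, 0 °C) should give the bicyclic 2-aryl enol ether F1. Hydrogenation over Rh/Al2O3 (H2, EtOAc, trace Et3N) should add both hydrogens to the convex face, restoring the cis ring fusion and placing the aryl group endo under neutral conditions. The fallback comes back to the route at 26.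

2. Step 2. The enolate may lose benzyloxide by β-elimination, and facial or dl/meso control may be incomplete in the radical-type coupling. Fallback: this uses none of 1–5 and sets out from commercial succinyl chloride and (R)-4-benzyloxazolidin-2-one (the enantiomer of 2). N-acylation (n-BuLi, THF, −78 °C) gives the succinyl bis-imide F2. Two successive titanium-enolate benzyloxymethylations (TiCl4, i-Pr2NEt, BnOCH2Cl, CH2Cl2, 0 °C), with the electrophile entering anti to the auxiliary benzyl group, should give the (2S,3S)-bis(benzyloxymethyl) bis-imide F3 without any β-alkoxy enolate. Hydrogenolysis (H2, Pd/C) gives the diol bis-imide F4, and TsOH-catalysed lactonisation comes back to the route at 7.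

3. Step 12. Enantio-induction may be insufficient or of unexpected sense, and the doubly ortho-substituted aryl ether may give trans product or ylide-derived by-products. Fallback: set out from alcohol 22 of insufficient enantiomeric purity. Esterification with (S)-naproxen chloride (Et3N, DMAP, CH2Cl2) gives the (S)-naproxen ester of 22 F5 together with the (S)-naproxen ester of ent-22 F6. The diastereomers are separated by chromatography or crystallisation, and F5 is cleaved with DIBAL-H (CH2Cl2, −78 °C), which comes back to the route at enantiopure 22.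

Further compounds
F1 | step 15 | (5S,6S)-2-aryl-6-aryl-3,7-dioxabicyclo[3.3.0]oct-1-ene, the enol ether from dehydration of 25 | COc1cc([C@H]2OCC3=C(c4cc(OC)c5c(c4)[C@@H](CO[Si](C)(C)C(C)(C)C)[C@@H](c4ccc(O[Si](C(C)C)(C(C)C)C(C)C)c(OC)c4)O5)OC[C@@H]23)ccc1O[Si](C(C)C)(C(C)C)C(C)C
F2 | step 2 | 1,4-bis[(R)-4-benzyl-2-oxooxazolidin-3-yl]butane-1,4-dione | O=C1OC[C@@H](Cc2ccccc2)N1C(=O)CCC(=O)N1[C@H](Cc2ccccc2)COC1=O
F3 | step 2 | (2S,3S)-1,4-bis[(R)-4-benzyl-2-oxooxazolidin-3-yl]-2,3-bis[(benzyloxy)methyl]butane-1,4-dione | O=C1OC[C@@H](Cc2ccccc2)N1C(=O)[C@H](COCc1ccccc1)[C@@H](COCc1ccccc1)C(=O)N1[C@H](Cc2ccccc2)COC1=O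
F4 | step 2 | (2S,3S)-1,4-bis[(R)-4-benzyl-2-oxooxazolidin-3-yl]-2,3-bis(hydroxymethyl)butane-1,4-dione | O=C1OC[C@@H](Cc2ccccc2)N1C(=O)[C@H](CO)[C@@H](CO)C(=O)N1[C@H](Cc2ccccc2)COC1=O
F5 | step 12 | (S)-2-(6-methoxynaphthalen-2-yl)propanoate ester of 22 | Brc1cc(OC)c2c(c1)[C@@H](COC(=O)[C@@H](C)c1ccc3cc(OC)ccc3c1)[C@@H](c1ccc(O[Si](C(C)C)(C(C)C)C(C)C)c(OC)c1)O2
F6 | step 12 | (S)-2-(6-methoxynaphthalen-2-yl)propanoate ester of ent-22 | Brc1cc(OC)c2c(c1)[C@H](COC(=O)[C@@H](C)c1ccc3cc(OC)ccc3c1)[C@H](c1ccc(O[Si](C(C)C)(C(C)C)C(C)C)c(OC)c1)O2
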